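**Retrosynthetic overview**
- The last skeletal C–O bond is the C3 ester, made by Mitsunobu inversion of the axial 3β-alcohol with the Z,Z acid. The acid comes from 3-methylfuran-2(5H)-one (Z alkene locked in the ring) and angelic acid. The diosphenol is carried as its methoxymethyl ether.
- Ring B is decorated from the C9=C10 enone: epoxidation and acid isomerisation give the C9 enol and C8 ketone, and acetone aldol–dehydration gives the C7 isopropylidene.
- The plan rests on ring A (C1, C2, C3, C4, C5, C10): it is the cyclopentanone ring of the commercial (S)-methylhydrindenedione plus one CH(CH3) carbon, C4, lodged between carbonyl carbon C3 and quaternary C5. Cutting C3–C4 and C4–C5 leaves the enone dithioketal of that dione and CH3CBr2Li.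
- Ring order: ring B and the five-membered ring are bought fused, and ring A becomes six-membered in step 2. C5 is bought, C4 is set in step 2, C3 in steps 3 and 15.

Key step: step 2

Remark: eremophilane numbering is used for the bicyclic compounds (ring A: C1–C5, C10; ring B: C5–C10), β is the face of the C5 methyl, and the target is (3R,4R,5R).

**Step 1**
Reactants: 1 (S)-7a-methyl-2,3,7,7a-tetrahydro-1H-indene-1,5(6H)-dione; 2 ethane-1,2-dithiol
Product: 3 (S)-7a-methyl-2,3,7,7a-tetrahydro-1H-indene-1,5(6H)-dione 5-(ethylene dithioketal)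
Conditions: p-TsOH·H2O (cat.), AcOH, rt
Reagents that add atoms: none
Why: Acid-catalysed dithioketalisation should take the conjugated carbonyl selectively, because the other carbonyl is a cyclopentanone flanked by the quaternary carbon, and the double bond stays in place as it does with steroidal 4-en-3-ones.

**Step 2**
Reactants: 3 (S)-7a-methyl-2,3,7,7a-tetrahydro-1H-indene-1,5(6H)-dione 5-(ethylene dithioketal); 4 1,1-dibromoethane
Product: 9 4β,5β-dimethyloctal-9-en-3-one 8-(ethylene dithioketal) (4R,5R), via 1,1-dibromoethyllithium 5 (not isolated), via dibromo alkoxide 6 (not isolated), via β-oxido carbenoid 7 (not isolated), via lithium enolate 8 (not isolated)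
Conditions: LiN(i-Pr)2, THF–Et2O, −100 °C, add 4; then 3, −100 → −90 °C; then n-BuLi (excess), −100 → −20 °C; AcOH, THF, −78 °C
Reagents that add atoms: none
Why: 1,1-Dibromoethyllithium adds to the cyclopentanone carbonyl on the face opposite the angular methyl and makes C3–C4; bromine–lithium exchange then gives a β-oxido carbenoid, and as bromide leaves C5 shifts from C3 to the electron-poor carbenoid carbon, which makes C4–C5 and delivers the C3–C4 lithium enolate directly. The closest known reaction type is the one-carbon ring enlargement of cycloalkanones through β-oxido carbenoids derived from dibromoalkyllithium adducts. Ring A is closed by insertion, not by cyclisation: a semipinacol-type 1,2-alkyl shift with retention at C5 turns the five-membered ring into the six-membered one. C4 is set on the quench, where the enolate should be protonated along the axial direction on the face anti to the axial C5 methyl, so the C4 methyl ends equatorial and cis to it; this is also the expected thermodynamic epimer, so NaOMe in MeOH could correct a mixture. The selectivity required is that quaternary C5 and not the C2 methylene shifts, which should follow from the better migrating ability of the more substituted, more electron-rich carbon; addition must also outrun enolisation, so the reagent is pre-formed at −100 °C and the exchange is run cold so that n-BuLi spares the dithiolane.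

**Step 3**
Reactants: 9 4β,5β-dimethyloctal-9-en-3-one 8-(ethylene dithioketal) (4R,5R)
Product: 10 3β-hydroxy-4β,5β-dimethyloctal-9-ene 8-(ethylene dithioketal) (3S,4R,5R)
Conditions: LiBH(s-Bu)3, THF, −78 °C; MeOH then aq. NaOH (no peroxide work-up)
Reagents that add atoms: none
Why: The bulky hydride should attack C3 from the equatorial α direction, because the axial β approach is blocked by the syn-axial C5 methyl, giving the axial 3β-alcohol cis to both methyls (substrate-controlled ketone reduction); the non-oxidative work-up spares the sulfur.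

**Step 4**
Reactants: 10 3β-hydroxy-4β,5β-dimethyloctal-9-ene 8-(ethylene dithioketal) (3S,4R,5R)
Product: 11 3β-hydroxy-4β,5β-dimethyloctal-9-en-8-one
Conditions: MeI, CaCO3, MeCN–H2O, 50 °C
Reagents that add atoms: water, O
Why: Alkylative dithioketal hydrolysis: S-methylation turns sulfur into a leaving group and the allylic thionium ion is captured by water, which should return the conjugated enone without touching the free alcohol.

**Step 5**
Reactants: 11 3β-hydroxy-4β,5β-dimethyloctal-9-en-8-one
Product: 12 9β,10β-epoxy-3β-hydroxy-4β,5β-dimethyldecal-8-one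
Conditions: 30% H2O2, NaOH (aq., cat.), MeOH, 0 °C → rt
Reagents that add atoms: hydrogen peroxide, OO
Why: Weitz–Scheffer nucleophilic epoxidation of the enone; the epoxide is drawn on the face of the C5 methyl by analogy with steroidal 4-en-3-ones, but its configuration does not matter because C9 and C10 become trigonal in step 6.

**Step 6**
Reactants: 12 9β,10β-epoxy-3β-hydroxy-4β,5β-dimethyldecal-8-one
Product: 13 3β,9-dihydroxy-4β,5β-dimethyloctal-9-en-8-one
Conditions: conc. H2SO4 (cat.), AcOH, 15 °C; then K2CO3, MeOH, rt, under Ar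
Reagents that add atoms: none
Why: Acid-catalysed isomerisation of an α,β-epoxy ketone to the diosphenol, the reaction type that turns 4,5-epoxy-3-keto steroids into 4-hydroxy-4-en-3-ones: the C10–O bond opens at the tertiary carbon and loss of the C9 proton gives the hydrogen-bonded enol, while the carbonate–methanol treatment returns any C3 acetate formed in the acetic acid to the alcohol.

**Step 7**
Reactants: 13 3β,9-dihydroxy-4β,5β-dimethyloctal-9-en-8-one
Product: 14 3β-hydroxy-9-(methoxymethoxy)-4β,5β-dimethyloctal-9-en-8-one
Conditions: MeOCH2Cl (1.1 equiv), i-Pr2NEt, CH2Cl2, 0 °C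
Reagents that add atoms: chloromethyl methyl ether, COCCl
Why: O-Alkylation of the acidic enol (pKa near 10) with an amine base and a slight excess of the chloride at 0 °C should be selective over the hindered, non-ionised axial secondary alcohol (Williamson-type acetal formation).

**Step 8**
Reactants: 14 3β-hydroxy-9-(methoxymethoxy)-4β,5β-dimethyloctal-9-en-8-one
Product: 15 9-(methoxymethoxy)-4β,5β-dimethyl-3β-(triethylsilyloxy)octal-9-en-8-one
Conditions: Et3SiOTf, 2,6-lutidine, CH2Cl2, −78 → 0 °C
Reagents that add atoms: triethylsilyl trifluoromethanesulfonate, CC[Si](CC)(CC)OS(=O)(=O)C(F)(F)F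
Why: Silylation with the silyl triflate and a pyridine base protects the crowded axial alcohol for the enolate chemistry, and triethylsilyl is chosen because it should go onto and later come off this oxygen under mild conditions.

**Step 9**
Reactants: 15 9-(methoxymethoxy)-4β,5β-dimethyl-3β-(triethylsilyloxy)octal-9-en-8-one
Product: 17 7α-(2-hydroxypropan-2-yl)-9-(methoxymethoxy)-4β,5β-dimethyl-3β-(triethylsilyloxy)octal-9-en-8-one, via lithium enolate 16 (not isolated)
Conditions: LiN(i-Pr)2, THF, −78 °C; acetone; AcOH quench at −78 °C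
Reagents that add atoms: acetone, CC(C)=O
Why: Kinetic deprotonation at C7, the only α-CH of the C8 ketone, gives the cross-conjugated lithium enolate, which should undergo aldol addition to acetone; the cold acidic quench guards against retro-aldol, and the C7 configuration (drawn trans to the C5 methyl) is erased in step 10.

**Step 10**
Reactants: 17 7α-(2-hydroxypropan-2-yl)-9-(methoxymethoxy)-4β,5β-dimethyl-3β-(triethylsilyloxy)octal-9-en-8-one
Product: 19 9-(methoxymethoxy)-3β-(triethylsilyloxy)eremophila-7(11),9-dien-8-one, via tertiary mesylate 18 (not isolated)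
Conditions: MsCl, Et3N, DMAP (cat.), CH2Cl2, 0 °C; then DBU, rt
Reagents that add atoms: none
Why: Mesylation of the tertiary carbinol and DBU-mediated E1cB elimination through the acidic C7 hydrogen should give the conjugated tetrasubstituted isopropylidene, the thermodynamically preferred alkene.

**Step 11**
Reactants: 19 9-(methoxymethoxy)-3β-(triethylsilyloxy)eremophila-7(11),9-dien-8-one
Product: 20 3β-hydroxy-9-(methoxymethoxy)eremophila-7(11),9-dien-8-one
Conditions: Bu4NF, AcOH, THF, 0 °C → rt
Reagents that add atoms: none
Why: Buffered fluoride cleaves the Si–O bond (desilylation), and the acetic acid keeps the medium mild enough for the dienone and the enol acetal.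

**Step 12**
Reactants: 21 3-methylfuran-2(5H)-one
Product: 23 4-methoxybenzyl (Z)-4-hydroxy-2-methylbut-2-enoate, via sodium carboxylate 22 (not isolated)
Conditions: NaOH (1.0 equiv), H2O–MeOH, rt; evaporate; 4-MeOC6H4CH2Cl, Bu4NI (cat.), DMF, 0 °C → rt
Reagents that add atoms: sodium hydroxide, [Na+].[OH-]; 4-methoxybenzyl chloride, COc1ccc(CCl)cc1
Why: Saponification opens the lactone to the carboxylate with the Z geometry fixed by the ring, and carboxylate O-alkylation without added base gives the ester, which is used at once without heat or acid so that it does not close back to the lactone.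

**Step 13**
Reactants: 23 4-methoxybenzyl (Z)-4-hydroxy-2-methylbut-2-enoate; 24 angelic acid
Product: 25 4-methoxybenzyl (Z)-2-methyl-4-{[(Z)-2-methylbut-2-enoyl]oxy}but-2-enoate
Conditions: PPh3, DIAD, THF, 0 °C
Reagents that add atoms: none
Why: Mitsunobu esterification activates the primary allylic alcohol and not the acid, so the angelate enters by SN2 displacement without the Z to E isomerisation that acyl activation of angelic acid invites.

**Step 14**
Reactants: 25 4-methoxybenzyl (Z)-2-methyl-4-{[(Z)-2-methylbut-2-enoyl]oxy}but-2-enoate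
Product: 26 (Z)-2-methyl-4-{[(Z)-2-methylbut-2-enoyl]oxy}but-2-enoic acid
Conditions: CF3CO2H, anisole, CH2Cl2, 0 °C
Reagents that add atoms: none
Why: Acidolysis of the 4-methoxybenzyl ester through the stabilised benzylic cation, which anisole traps (Friedel–Crafts alkylation), should free the acid at 0 °C without hydrolytic conditions that would endanger the allylic ester; the acid is used directly.

**Step 15**
Reactants: 20 3β-hydroxy-9-(methoxymethoxy)eremophila-7(11),9-dien-8-one; 26 (Z)-2-methyl-4-{[(Z)-2-methylbut-2-enoyl]oxy}but-2-enoic acid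
Product: 27 9-(methoxymethoxy)-8-oxoeremophila-7(11),9-dien-3α-yl (Z)-2-methyl-4-{[(Z)-2-methylbut-2-enoyl]oxy}but-2-enoate
Conditions: PPh3, DIAD, toluene, 0 °C → rt
Reagents that add atoms: none
Why: Mitsunobu reaction: the axial 3β-oxyphosphonium group should be displaced by the carboxylate from the α face with inversion (SN2), which sets the equatorial (3R) ester, and because the alcohol and not the acid is activated both Z alkenes of the side chain are kept.

**Step 16**
Reactants: 27 9-(methoxymethoxy)-8-oxoeremophila-7(11),9-dien-3α-yl (Z)-2-methyl-4-{[(Z)-2-methylbut-2-enoyl]oxy}but-2-enoate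
Product: 28 CNP0301409.1, 9-hydroxy-8-oxoeremophila-7(11),9-dien-3α-yl (Z)-2-methyl-4-{[(Z)-2-methylbut-2-enoyl]oxy}but-2-enoate (3R,4R,5R)
Conditions: CF3CO2H–CH2Cl2–H2O, 0 °C
Reagents that add atoms: none
Why: Acid-catalysed cleavage of the enol methoxymethyl acetal, more labile than an alkyl one because the enol is the better leaving group, should free the diosphenol under cold, brief conditions that the Z-configured esters should tolerate.

**Compound list**
1 | (S)-7a-methyl-2,3,7,7a-tetrahydro-1H-indene-1,5(6H)-dione | C[C@]12CCC(=O)C=C1CCC2=O | starting material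
2 | ethane-1,2-dithiol | SCCS | starting material
3 | (S)-7a-methyl-2,3,7,7a-tetrahydro-1H-indene-1,5(6H)-dione 5-(ethylene dithioketal) | O=C1CCC2=CC3(SCCS3)CC[C@]12C | intermediate
4 | 1,1-dibromoethane | CC(Br)Br | starting material
5 | 1,1-dibromoethyllithium | [Li]C(C)(Br)Br | intermediate
6 | lithium alkoxide of the 1-(1,1-dibromoethyl) carbinol from 3 (oxygen cis to the angular methyl) | [Li]O[C@@]1(C(C)(Br)Br)CCC2=CC3(SCCS3)CC[C@]12C | intermediate
7 | β-oxido carbenoid, the 1-bromo-1-lithioethyl lithium alkoxide (carbenoid carbon not defined) | [Li]O[C@@]1(C(C)(Br)[Li])CCC2=CC3(SCCS3)CC[C@]12C | intermediate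
8 | lithium C3–C4 enolate of 9 | CC1=C(O[Li])CCC2=CC3(SCCS3)CC[C@]12C | intermediate
9 | 4β,5β-dimethyloctal-9-en-3-one 8-(ethylene dithioketal), (4R,5R) | C[C@H]1C(=O)CCC2=CC3(SCCS3)CC[C@]12C | intermediate
10 | 3β-hydroxy-4β,5β-dimethyloctal-9-ene 8-(ethylene dithioketal), (3S,4R,5R), axial alcohol | O[C@H]1CCC2=CC3(SCCS3)CC[C@]2(C)[C@H]1C | intermediate
11 | 3β-hydroxy-4β,5β-dimethyloctal-9-en-8-one | O[C@H]1CCC2=CC(=O)CC[C@]2(C)[C@H]1C | intermediate
12 | 9β,10β-epoxy-3β-hydroxy-4β,5β-dimethyldecal-8-one (the 9α,10α epoxide would serve equally) | O[C@H]1CC[C@]23O[C@H]2C(=O)CC[C@]3(C)[C@H]1C | intermediate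
13 | 3β,9-dihydroxy-4β,5β-dimethyloctal-9-en-8-one (diosphenol) | O[C@H]1CCC2=C(O)C(=O)CC[C@]2(C)[C@H]1C | intermediate
14 | 3β-hydroxy-9-(methoxymethoxy)-4β,5β-dimethyloctal-9-en-8-one | O[C@H]1CCC2=C(OCOC)C(=O)CC[C@]2(C)[C@H]1C | intermediate
15 | 9-(methoxymethoxy)-4β,5β-dimethyl-3β-(triethylsilyloxy)octal-9-en-8-one | CC[Si](CC)(CC)O[C@H]1CCC2=C(OCOC)C(=O)CC[C@]2(C)[C@H]1C | intermediate
16 | lithium C7–C8 enolate of 15 | CC[Si](CC)(CC)O[C@H]1CCC2=C(OCOC)C(O[Li])=CC[C@]2(C)[C@H]1C | intermediate
17 | 7α-(2-hydroxypropan-2-yl)-9-(methoxymethoxy)-4β,5β-dimethyl-3β-(triethylsilyloxy)octal-9-en-8-one (either C7 epimer serves) | CC[Si](CC)(CC)O[C@H]1CCC2=C(OCOC)C(=O)[C@H](C(C)(C)O)C[C@]2(C)[C@H]1C | intermediate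
18 | tertiary methanesulfonate of 17 | CC[Si](CC)(CC)O[C@H]1CCC2=C(OCOC)C(=O)[C@H](C(C)(C)OS(C)(=O)=O)C[C@]2(C)[C@H]1C | intermediate
19 | 9-(methoxymethoxy)-3β-(triethylsilyloxy)eremophila-7(11),9-dien-8-one | CC[Si](CC)(CC)O[C@H]1CCC2=C(OCOC)C(=O)C(=C(C)C)C[C@]2(C)[C@H]1C | intermediate
20 | 3β-hydroxy-9-(methoxymethoxy)eremophila-7(11),9-dien-8-one | O[C@H]1CCC2=C(OCOC)C(=O)C(=C(C)C)C[C@]2(C)[C@H]1C | intermediate
21 | 3-methylfuran-2(5H)-one | CC1=CCOC1=O | starting material
22 | sodium (Z)-4-hydroxy-2-methylbut-2-enoate | OC/C=C(/C)C(=O)[O-].[Na+] | intermediate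
23 | 4-methoxybenzyl (Z)-4-hydroxy-2-methylbut-2-enoate | OC/C=C(/C)C(=O)OCc1ccc(OC)cc1 | intermediate
24 | angelic acid, (Z)-2-methylbut-2-enoic acid | C/C=C(/C)C(=O)O | starting material
25 | 4-methoxybenzyl (Z)-2-methyl-4-{[(Z)-2-methylbut-2-enoyl]oxy}but-2-enoate | C/C=C(/C)C(=O)OC/C=C(/C)C(=O)OCc1ccc(OC)cc1 | intermediate
26 | (Z)-2-methyl-4-{[(Z)-2-methylbut-2-enoyl]oxy}but-2-enoic acid | C/C=C(/C)C(=O)OC/C=C(/C)C(=O)O | intermediate
27 | 9-(methoxymethoxy)-8-oxoeremophila-7(11),9-dien-3α-yl ester of 26 | C/C=C(/C)C(=O)OC/C=C(/C)C(=O)O[C@@H]1CCC2=C(OCOC)C(=O)C(=C(C)C)C[C@]2(C)[C@H]1C | intermediate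
28 | CNP0301409.1, (3R,4R,5R) | C/C=C(/C)C(=O)OC/C=C(/C)C(=O)O[C@@H]1CCC2=C(O)C(=O)C(=C(C)C)C[C@]2(C)[C@H]1C | target

**Step count and risks**
Total: 16 steps. Longest linear sequence: 13 steps (steps 1–11, 15 and 16, from 1); the side-chain acid takes steps 12–14.

Steps most likely to fail:

1. Step 2. The basic, thermally fragile 1,1-dibromoethyllithium may enolise the hindered cyclopentanone or decompose before it adds, surplus n-BuLi may attack the dithiolane, and the carbenoid may be lost to other pathways before C5 migrates. The fallback generates the carbenoid by sulfoxide–magnesium exchange, a known way to enlarge cyclic ketones by one substituted carbon, and sets out from 3. Ethyl p-tolyl sulfoxide is chlorinated with N-chlorosuccinimide to 1-chloroethyl p-tolyl sulfoxide F1. Its lithium carbanion (LiN(i-Pr)2, THF, −78 °C) is stable at that temperature and should add to 3 to give the isolable chlorohydrin sulfoxide adduct F2. Treatment with t-BuMgCl and then i-PrMgCl (THF, 0 °C → rt) should form the magnesium alkoxide and exchange the sulfinyl group for magnesium. The resulting β-oxido carbenoid rearranges to the same C3–C4 enolate, and protonation comes back to the route at 9.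

2. Step 15. The crowded axial hydroxyl may be slow to form the oxyphosphonium ion and the bulky, weakly acidic carboxylate slow to displace it, so that elimination toward C2 or C4, or acyl transfer with retention, takes over. The fallback separates inversion from acylation and sets out from 20. Mitsunobu reaction with the small, more acidic 4-nitrobenzoic acid (PPh3, DIAD, toluene) should give the inverted 3α-(4-nitrobenzoate) F3. Methanolysis (K2CO3, MeOH) frees the equatorial 3α-alcohol F4. This less hindered alcohol is acylated with retention by the mixed anhydride of 26 and 2,4,6-trichlorobenzoyl chloride (Et3N, toluene, no DMAP, to keep the Z alkenes), which comes back to the route at 27.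

3. Step 6. In the acidic medium the free axial hydroxyl may be esterified or may trap the C10 cation across ring A as a bridged ether, in competition with loss of the C9 proton. The fallback masks the hydroxyl before the acid step and sets out from 12. Acetylation (Ac2O, DMAP, pyridine) gives the 3β-acetoxy epoxy ketone F5. The same H2SO4/AcOH isomerisation gives the 3β-acetoxy diosphenol F6, and MeOCH2Cl with i-Pr2NEt gives its methoxymethyl ether F7. Methanolysis of the acetate (K2CO3, MeOH) comes back to the route at 14.

**Further compounds**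
F1 | step 2 | 1-chloroethyl p-tolyl sulfoxide (mixture of stereoisomers) | CC(Cl)S(=O)c1ccc(C)cc1
F2 | step 2 | chlorohydrin sulfoxide adduct of 3, 1-[1-chloro-1-(p-tolylsulfinyl)ethyl] carbinol (oxygen cis to the angular methyl; other new centres not defined) | O[C@@]1(C(C)(Cl)S(=O)c2ccc(C)cc2)CCC2=CC3(SCCS3)CC[C@]12C
F3 | step 15 | 9-(methoxymethoxy)-8-oxoeremophila-7(11),9-dien-3α-yl 4-nitrobenzoate | O=C(O[C@@H]1CCC2=C(OCOC)C(=O)C(=C(C)C)C[C@]2(C)[C@H]1C)c1ccc(cc1)[N+](=O)[O-]
F4 | step 15 | 3α-hydroxy-9-(methoxymethoxy)eremophila-7(11),9-dien-8-one | O[C@@H]1CCC2=C(OCOC)C(=O)C(=C(C)C)C[C@]2(C)[C@H]1C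
F5 | step 6 | 3β-acetoxy-9β,10β-epoxy-4β,5β-dimethyldecal-8-one | CC(=O)O[C@H]1CC[C@]23O[C@H]2C(=O)CC[C@]3(C)[C@H]1C
F6 | step 6 | 3β-acetoxy-9-hydroxy-4β,5β-dimethyloctal-9-en-8-one | CC(=O)O[C@H]1CCC2=C(O)C(=O)CC[C@]2(C)[C@H]1C
F7 | step 6 | 3β-acetoxy-9-(methoxymethoxy)-4β,5β-dimethyloctal-9-en-8-one | CC(=O)O[C@H]1CCC2=C(OCOC)C(=O)CC[C@]2(C)[C@H]1C
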